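**Plan**

Retrosynthesis: the lactol stereocentre is set last. Ring D is opened at its lactol C–O and lactone C–O bonds to an acetal and a tert-butyl ester on ring B, and ring C is cut at its aryl ester C–O bond. Ring B is then cut at four of its C–C bonds into a diazo ketoester and 1-siloxypropyne, and the aryl vinyl ether C–O bond separates a ring A salicylate (from creosol) from formylated methyl 3,3-dimethoxypropanoate.
Enabling feature: ring B is a hexasubstituted benzene whose carbons carry, in ring order, the ether O to ring A, the ester O of ring C, CH3, OH, the ring D carbonyl carbon and the ring D lactol carbon. Ester O and OH are meta across the methyl carbon, the pattern left by a ketene carbonyl carbon and a methyl siloxyalkyne, while the two ring D carbons and the ether carbon map onto the ester-bearing ketene carbon and its aryloxyvinyl group.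
Forward order: ring A salicylate, vinyl ether, diazo ketoester, ring B by photochemical benzannulation, ring C by lactonisation, ring D by acid unmasking.
Stereochemistry: the only stereocentre (lactol carbon, R) comes from a catalyst-controlled acylation of the racemising lactol and is released by neutral enzymatic alcoholysis with retention.

Key step: step 13

Assumption: the lactol carbon of ring D is a hemiacetal centre that racemises through the ring-opened formyl acid under base, so it is taken to be configurationally stable only in neutral aprotic medium at or below room temperature; the sense of induction of the acylation catalyst must be confirmed on the first run (both antipodes are available).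

Ar = 2-(benzyloxy)-6-[(benzyloxy)carbonyl]-3-methoxy-5-methylphenyl (the protected ring A unit).

**Route**

Step 1
Reactants: 1 2-methoxy-4-methylphenol (creosol)
Product: 2 2-hydroxy-3-methoxy-5-methylbenzaldehyde
Conditions: MgCl2, Et3N, (CH2O)n, MeCN, reflux
Reagents that add atoms: paraformaldehyde (formaldehyde), C=O
Why: Magnesium-mediated ortho-formylation (Casnati–Skattebøl), in which the magnesium phenoxide delivers formaldehyde to the only free ortho carbon and a second formaldehyde oxidises the benzylic alkoxide.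

Step 2
Reactants: 2 2-hydroxy-3-methoxy-5-methylbenzaldehyde
Product: 3 2-(benzyloxy)-3-methoxy-5-methylbenzaldehyde
Conditions: BnBr, K2CO3, DMF, rt
Reagents that add atoms: benzyl bromide, BrCc1ccccc1
Why: Williamson etherification of the only phenol, which protects the oxygen that becomes the free ring A hydroxyl.

Step 3
Reactants: 3 2-(benzyloxy)-3-methoxy-5-methylbenzaldehyde
Product: 5 2-(benzyloxy)-3-methoxy-5-methylphenol, via 2-(benzyloxy)-3-methoxy-5-methylphenyl formate 4 (not isolated)
Conditions: mCPBA, CH2Cl2, 0 °C → rt; aq. NaHCO3 wash; then K2CO3 (cat.), MeOH, rt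
Reagents that add atoms: 3-chloroperoxybenzoic acid, OOC(=O)c1cccc(Cl)c1
Why: Baeyer–Villiger oxidation of an electron-rich ortho-alkoxybenzaldehyde (Dakin-type), in which the aryl group migrates and the aryl formate is methanolysed to the phenol.

Step 4
Reactants: 5 2-(benzyloxy)-3-methoxy-5-methylphenol
Product: 6 3-(benzyloxy)-2-hydroxy-4-methoxy-6-methylbenzaldehyde
Conditions: MgCl2, Et3N, (CH2O)n, MeCN, reflux
Reagents that add atoms: paraformaldehyde (formaldehyde), C=O
Why: Casnati–Skattebøl ortho-formylation again, which is strictly ortho-selective and has a single free ortho carbon (between OH and CH3) to choose from.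

Step 5
Reactants: 6 3-(benzyloxy)-2-hydroxy-4-methoxy-6-methylbenzaldehyde
Product: 7 3-(benzyloxy)-2-hydroxy-4-methoxy-6-methylbenzoic acid
Conditions: NaClO2, NaH2PO4, 2-methyl-2-butene, t-BuOH/H2O, rt
Reagents that add atoms: sodium chlorite, [Na+].[O-]Cl=O
Why: Pinnick oxidation of the aldehyde, with the alkene scavenger removing hypochlorous acid before it can chlorinate the electron-rich ring.

Step 6
Reactants: 7 3-(benzyloxy)-2-hydroxy-4-methoxy-6-methylbenzoic acid
Product: 8 benzyl 3-(benzyloxy)-2-hydroxy-4-methoxy-6-methylbenzoate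
Conditions: BnBr, KHCO3, DMF, rt
Reagents that add atoms: benzyl bromide, BrCc1ccccc1
Why: Carboxylate alkylation with a base too weak to deprotonate the hydrogen-bonded ortho phenol, which gives the ester and leaves the phenol free for vinylation.

Step 7
Reactants: 9 methyl 3,3-dimethoxypropanoate
Product: 11 methyl (Z)-2-(dimethoxymethyl)-3-(tosyloxy)prop-2-enoate, via sodium formyl ester enolate 10 (not isolated)
Conditions: NaH, HCO2Me, THF, 0 °C → rt; then TsCl, 0 °C → rt
Reagents that add atoms: methyl formate, COC=O; p-toluenesulfonyl chloride, Cc1ccc(cc1)S(Cl)(=O)=O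
Why: Crossed Claisen formylation of the ester enolate gives the chelated sodium enolate, which is sulfonylated on oxygen to a vinylogous acyl tosylate.

Step 8
Reactants: 8 benzyl 3-(benzyloxy)-2-hydroxy-4-methoxy-6-methylbenzoate; 11 methyl (Z)-2-(dimethoxymethyl)-3-(tosyloxy)prop-2-enoate
Product: 12 benzyl 3-(benzyloxy)-2-{[(1E)-2-(dimethoxymethyl)-3-methoxy-3-oxoprop-1-en-1-yl]oxy}-4-methoxy-6-methylbenzoate
Conditions: Cs2CO3, 1,4-diazabicyclo[2.2.2]octane (20 mol%), MeCN, 0 °C → rt
Reagents that add atoms: none
Why: Vinylic nucleophilic substitution by addition–elimination, in which the phenoxide (helped by the vinylammonium salt formed from the amine catalyst) displaces tosylate at the ester-activated CH carbon and equilibration should favour the E enol ether; the Z isomer, if present, should converge in step 13.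

Step 9
Reactants: 12 benzyl 3-(benzyloxy)-2-{[(1E)-2-(dimethoxymethyl)-3-methoxy-3-oxoprop-1-en-1-yl]oxy}-4-methoxy-6-methylbenzoate
Product: 13 (2E)-3-(ArO)-2-(dimethoxymethyl)prop-2-enoic acid
Conditions: LiOH, THF/H2O, 0 °C → rt; then 0.5 M HCl to pH 4, 0 °C
Reagents that add atoms: lithium hydroxide, [Li+].[OH-]
Why: Saponification of the acrylate methyl ester, with the ring A benzyl ester shielded by two ortho substituents and a cold, mildly acidic work-up that keeps the acetal.

Step 10
Reactants: 13 (2E)-3-(ArO)-2-(dimethoxymethyl)prop-2-enoic acid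
Product: 15 tert-butyl (4E)-5-(ArO)-4-(dimethoxymethyl)-3-oxopent-4-enoate, via acyl imidazolide 14 (not isolated)
Conditions: 1,1'-carbonyldiimidazole, THF, rt; then Mg(O2CCH2CO2t-Bu)2, THF, rt → 40 °C
Reagents that add atoms: magnesium bis(mono-tert-butyl malonate), [Mg+2].[O-]C(=O)CC(=O)OC(C)(C)C.[O-]C(=O)CC(=O)OC(C)(C)C; 1,1'-carbonyldiimidazole (supplies the imidazole ring of 14), O=C(n1ccnc1)n1ccnc1
Why: Masamune–Brooks decarboxylative Claisen condensation of the acyl imidazolide with a magnesium malonate half ester, under near-neutral conditions that spare acetal, enol ether and benzyl ester.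

Step 11
Reactants: 15 tert-butyl (4E)-5-(ArO)-4-(dimethoxymethyl)-3-oxopent-4-enoate
Product: 16 tert-butyl (4E)-5-(ArO)-2-diazo-4-(dimethoxymethyl)-3-oxopent-4-enoate
Conditions: 4-acetamidobenzenesulfonyl azide, Et3N, MeCN, 0 °C → rt
Reagents that add atoms: 4-acetamidobenzenesulfonyl azide, CC(=O)Nc1ccc(cc1)S(=O)(=O)N=[N+]=[N-]
Why: Regitz diazo transfer to the doubly activated methylene, which also removes the enolisable position of the ketoester.

Step 12
Reactants: 17 propyne
Product: 20 triisopropyl(prop-1-yn-1-yloxy)silane, via prop-1-ynyllithium 18 (not isolated), via lithium prop-1-yn-1-olate 19 (not isolated)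
Conditions: n-BuLi, THF, −78 °C; then LiOOt-Bu (from t-BuOOH and LiN(SiMe3)2), −78 → 0 °C; then i-Pr3SiOSO2CF3, −78 °C
Reagents that add atoms: tert-butyl hydroperoxide (as its lithium salt), CC(C)(C)OO; triisopropylsilyl trifluoromethanesulfonate, CC(C)[Si](C(C)C)(C(C)C)OS(=O)(=O)C(F)(F)F
Why: Oxidation of the lithium acetylide by lithium tert-butyl peroxide gives the ynolate, which the bulky silyl triflate traps on oxygen to a stable siloxyalkyne.

Step 13
Reactants: 16 tert-butyl (4E)-5-(ArO)-2-diazo-4-(dimethoxymethyl)-3-oxopent-4-enoate; 20 triisopropyl(prop-1-yn-1-yloxy)silane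
Product: 25 benzyl 3-(benzyloxy)-2-[3-(tert-butoxycarbonyl)-2-(dimethoxymethyl)-6-hydroxy-5-methyl-4-(triisopropylsilyloxy)phenoxy]-4-methoxy-6-methylbenzoate, via vinylketene 21 (not isolated), via cyclobutenone 22 (not isolated), via dienylketene 23 (not isolated), via cyclohexadienone 24 (not isolated)
Conditions: 20 (2.5 equiv), hν (medium-pressure Hg lamp, Pyrex filter, >300 nm), ClCH2CH2Cl, degassed, rt; then 80 °C
Reagents that add atoms: none
Why: Proposed new method: light expels N2 and the aryloxyvinyl group migrates to the carbene carbon (Wolff rearrangement) to give the ester-substituted vinylketene 21, whose ketene C=C adds the electron-rich alkyne in a [2+2] sense to cyclobutenone 22; warming opens 22 (4π electrocyclic opening) to dienylketene 23, which closes ring B by a thermal disrotatory 6π electrocyclisation between the ketene carbon and the aryloxy-bearing vinyl terminus to give dienone 24, and tautomerisation of its one ring hydrogen gives the phenol. The closest known reaction type is the photo-Wolff vinylketene benzannulation of α,β-unsaturated diazomethyl ketones with siloxyalkynes (Danheiser benzannulation), which has not been shown on a 2-diazo-3-oxo ester or with a β-aryloxy substituent; an acceptor-substituted ketene should be more, not less, electrophilic towards the ynol ether, and Wolff rearrangement of 2-diazo-1,3-dicarbonyl compounds with migration of the ketone substituent is well established. The selectivity needed is regiochemical: the nucleophilic methyl-bearing alkyne carbon bonds to the ketene carbonyl carbon and the siloxy carbon to the ester-bearing carbon, as the polarisation of both partners dictates, so that methyl ends next to the new phenol and the silyl ether next to the ester. No stereocentre survives, because the sp3 carbon of 24 is lost on aromatisation, and either geometry of the aryloxyvinyl unit should converge, since the 4π steps are reversible and the enone isomerises under irradiation. An excess of 20 in an aprotic solvent is used so that the ketene is not diverted through its ester carbonyl or the neighbouring acetal oxygen.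

Step 14
Reactants: 25 benzyl 3-(benzyloxy)-2-[3-(tert-butoxycarbonyl)-2-(dimethoxymethyl)-6-hydroxy-5-methyl-4-(triisopropylsilyloxy)phenoxy]-4-methoxy-6-methylbenzoate
Product: 26 2-[3-(tert-butoxycarbonyl)-2-(dimethoxymethyl)-6-hydroxy-5-methyl-4-(triisopropylsilyloxy)phenoxy]-3-hydroxy-4-methoxy-6-methylbenzoic acid
Conditions: H2 (1 atm), 10% Pd/C, EtOAc, rt
Reagents that add atoms: none
Why: Hydrogenolysis cleaves the benzyl ester and the benzyl ether, while acetal, silyl ether, tert-butyl ester and diaryl ether are inert in neutral ethyl acetate.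

Step 15
Reactants: 26 2-[3-(tert-butoxycarbonyl)-2-(dimethoxymethyl)-6-hydroxy-5-methyl-4-(triisopropylsilyloxy)phenoxy]-3-hydroxy-4-methoxy-6-methylbenzoic acid
Product: 27 tert-butyl 6-(dimethoxymethyl)-4-hydroxy-3-methoxy-1,9-dimethyl-11-oxo-8-(triisopropylsilyloxy)-11H-dibenzo[b,e][1,4]dioxepine-7-carboxylate (depsidone, ring C closed)
Conditions: EDC·HCl, 4-(dimethylamino)pyridine (cat.), CH2Cl2 (2 mM), 0 °C → rt
Reagents that add atoms: none
Why: Carbodiimide lactonisation (Steglich type) at high dilution, in which only the ring B phenol ortho to the ether bridge can reach the activated acid and so closes the seven-membered ring C.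

Step 16
Reactants: 27 tert-butyl 6-(dimethoxymethyl)-4-hydroxy-3-methoxy-1,9-dimethyl-11-oxo-8-(triisopropylsilyloxy)-11H-dibenzo[b,e][1,4]dioxepine-7-carboxylate
Product: 28 tert-butyl 6-(dimethoxymethyl)-4,8-dihydroxy-3-methoxy-1,9-dimethyl-11-oxo-11H-dibenzo[b,e][1,4]dioxepine-7-carboxylate
Conditions: Bu4NF, AcOH (1:1), THF, 0 °C
Reagents that add atoms: none
Why: Fluoride cleavage of the aryl silyl ether, buffered with acetic acid so that the aryl lactone of ring C is not opened.

Step 17
Reactants: 28 tert-butyl 6-(dimethoxymethyl)-4,8-dihydroxy-3-methoxy-1,9-dimethyl-11-oxo-11H-dibenzo[b,e][1,4]dioxepine-7-carboxylate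
Product: 29 racemic lactol (ring D closed as the hydroxy lactone; racemate of 31)
Conditions: CF3CO2H/H2O/CH2Cl2 (5:1:5), 0 °C → rt
Reagents that add atoms: water, O
Why: Aqueous acid removes the tert-butyl ester and hydrolyses the acetal, and the ortho acid and aldehyde close ring D by ring–chain tautomerism, here without stereocontrol.

Step 18
Reactants: 29 racemic lactol
Product: 30 (R)-lactol propanoate with both phenols also propanoylated (tripropanoate of 31)
Conditions: benzotetramisole [2-phenyl-2,3-dihydroimidazo[2,1-b][1,3]benzothiazole] (10 mol%, its enantiomer chosen for the drawn configuration of 30), (EtCO)2O, i-Pr2NEt, CHCl3, 0 °C → rt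
Reagents that add atoms: propionic anhydride, CCC(=O)OC(=O)CC
Why: Acylative dynamic kinetic resolution of a lactol with a chiral isothiourea, in which the amine base racemises 29 through the ring-opened formyl carboxylate while the chiral N-acyl ammonium ion propanoylates the R lactol faster and so fixes the stereocentre as a stable acylal; the phenols are acylated without stereochemical consequence.

Step 19
Reactants: 30 (R)-lactol propanoate with both phenols also propanoylated
Product: 31 CNP0211607.1, the (R)-lactol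
Conditions: Candida antarctica lipase B (immobilised), n-BuOH, t-BuOMe, 4 Å sieves, 10 °C
Reagents that add atoms: none
Why: Lipase-catalysed alcoholysis attacks only the acyl carbons of the three activated esters (two aryl, one acylal) in neutral anhydrous medium, so the C–O bond at the stereocentre is untouched and the R configuration is retained.

**Compound list**

1 | 2-methoxy-4-methylphenol (creosol) | COc1cc(C)ccc1O | starting material
2 | 2-hydroxy-3-methoxy-5-methylbenzaldehyde | COc1cc(C)cc(C=O)c1O | intermediate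
3 | 2-(benzyloxy)-3-methoxy-5-methylbenzaldehyde | COc1cc(C)cc(C=O)c1OCc1ccccc1 | intermediate
4 | 2-(benzyloxy)-3-methoxy-5-methylphenyl formate | COc1cc(C)cc(OC=O)c1OCc1ccccc1 | intermediate
5 | 2-(benzyloxy)-3-methoxy-5-methylphenol | COc1cc(C)cc(O)c1OCc1ccccc1 | intermediate
6 | 3-(benzyloxy)-2-hydroxy-4-methoxy-6-methylbenzaldehyde | COc1cc(C)c(C=O)c(O)c1OCc1ccccc1 | intermediate
7 | 3-(benzyloxy)-2-hydroxy-4-methoxy-6-methylbenzoic acid | COc1cc(C)c(C(=O)O)c(O)c1OCc1ccccc1 | intermediate
8 | benzyl 3-(benzyloxy)-2-hydroxy-4-methoxy-6-methylbenzoate | COc1cc(C)c(C(=O)OCc2ccccc2)c(O)c1OCc1ccccc1 | intermediate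
9 | methyl 3,3-dimethoxypropanoate | COC(=O)CC(OC)OC | starting material
10 | sodium (Z)-2-(dimethoxymethyl)-3-methoxy-3-oxoprop-1-en-1-olate | [Na+].[O-]/C=C(\C(=O)OC)C(OC)OC | intermediate
11 | methyl (Z)-2-(dimethoxymethyl)-3-(tosyloxy)prop-2-enoate | COC(=O)/C(=C\OS(=O)(=O)c1ccc(C)cc1)C(OC)OC | intermediate
12 | benzyl 3-(benzyloxy)-2-{[(1E)-2-(dimethoxymethyl)-3-methoxy-3-oxoprop-1-en-1-yl]oxy}-4-methoxy-6-methylbenzoate | COc1cc(C)c(C(=O)OCc2ccccc2)c(O/C=C(/C(=O)OC)C(OC)OC)c1OCc1ccccc1 | intermediate
13 | (2E)-3-{2-(benzyloxy)-6-[(benzyloxy)carbonyl]-3-methoxy-5-methylphenoxy}-2-(dimethoxymethyl)prop-2-enoic acid | COc1cc(C)c(C(=O)OCc2ccccc2)c(O/C=C(/C(=O)O)C(OC)OC)c1OCc1ccccc1 | intermediate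
14 | acyl imidazolide of 13 (1H-imidazol-1-yl ketone, E) | COc1cc(C)c(C(=O)OCc2ccccc2)c(O/C=C(/C(=O)n2ccnc2)C(OC)OC)c1OCc1ccccc1 | intermediate
15 | tert-butyl (4E)-5-{2-(benzyloxy)-6-[(benzyloxy)carbonyl]-3-methoxy-5-methylphenoxy}-4-(dimethoxymethyl)-3-oxopent-4-enoate | COc1cc(C)c(C(=O)OCc2ccccc2)c(O/C=C(/C(=O)CC(=O)OC(C)(C)C)C(OC)OC)c1OCc1ccccc1 | intermediate
16 | tert-butyl (4E)-5-{2-(benzyloxy)-6-[(benzyloxy)carbonyl]-3-methoxy-5-methylphenoxy}-2-diazo-4-(dimethoxymethyl)-3-oxopent-4-enoate | COc1cc(C)c(C(=O)OCc2ccccc2)c(O/C=C(/C(=O)C(=[N+]=[N-])C(=O)OC(C)(C)C)C(OC)OC)c1OCc1ccccc1 | intermediate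
17 | propyne | CC#C | starting material
18 | prop-1-ynyllithium | [Li]C#CC | intermediate
19 | lithium prop-1-yn-1-olate | CC#C[O-].[Li+] | intermediate
20 | triisopropyl(prop-1-yn-1-yloxy)silane | CC#CO[Si](C(C)C)(C(C)C)C(C)C | intermediate
21 | vinylketene: tert-butyl 4-(ArO)-3-(dimethoxymethyl)-2-(oxomethylidene)but-3-enoate (aryloxy cis to the acetal carbon) | COc1cc(C)c(C(=O)OCc2ccccc2)c(O/C=C(/C(=C=O)C(=O)OC(C)(C)C)C(OC)OC)c1OCc1ccccc1 | intermediate
22 | cyclobutenone: tert-butyl 1-[2-(ArO)-1-(dimethoxymethyl)ethenyl]-3-methyl-4-oxo-2-(triisopropylsilyloxy)cyclobut-2-ene-1-carboxylate (racemic) | COc1cc(C)c(C(=O)OCc2ccccc2)c(O/C=C(/C2(C(=O)OC(C)(C)C)C(=O)C(C)=C2O[Si](C(C)C)(C(C)C)C(C)C)C(OC)OC)c1OCc1ccccc1 | intermediate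
23 | dienylketene: tert-butyl 2-[2-(ArO)-1-(dimethoxymethyl)ethenyl]-4-methyl-5-oxo-3-(triisopropylsilyloxy)penta-2,4-dienoate (vinyl group cis to the ketenyl group) | COc1cc(C)c(C(=O)OCc2ccccc2)c(O/C=C(/C(C(=O)OC(C)(C)C)=C(/O[Si](C(C)C)(C(C)C)C(C)C)C(C)=C=O)C(OC)OC)c1OCc1ccccc1 | intermediate
24 | cyclohexadienone: tert-butyl 3-(ArO)-2-(dimethoxymethyl)-5-methyl-4-oxo-6-(triisopropylsilyloxy)cyclohexa-1,5-diene-1-carboxylate (racemic) | COc1cc(C)c(C(=O)OCc2ccccc2)c(OC2C(=O)C(C)=C(O[Si](C(C)C)(C(C)C)C(C)C)C(C(=O)OC(C)(C)C)=C2C(OC)OC)c1OCc1ccccc1 | intermediate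
25 | benzyl 3-(benzyloxy)-2-[3-(tert-butoxycarbonyl)-2-(dimethoxymethyl)-6-hydroxy-5-methyl-4-(triisopropylsilyloxy)phenoxy]-4-methoxy-6-methylbenzoate | COc1cc(C)c(C(=O)OCc2ccccc2)c(Oc2c(O)c(C)c(O[Si](C(C)C)(C(C)C)C(C)C)c(C(=O)OC(C)(C)C)c2C(OC)OC)c1OCc1ccccc1 | intermediate
26 | 2-[3-(tert-butoxycarbonyl)-2-(dimethoxymethyl)-6-hydroxy-5-methyl-4-(triisopropylsilyloxy)phenoxy]-3-hydroxy-4-methoxy-6-methylbenzoic acid | COc1cc(C)c(C(=O)O)c(Oc2c(O)c(C)c(O[Si](C(C)C)(C(C)C)C(C)C)c(C(=O)OC(C)(C)C)c2C(OC)OC)c1O | intermediate
27 | tert-butyl 6-(dimethoxymethyl)-4-hydroxy-3-methoxy-1,9-dimethyl-11-oxo-8-(triisopropylsilyloxy)-11H-dibenzo[b,e][1,4]dioxepine-7-carboxylate | COc1cc(C)c2c(c1O)Oc1c(c(C)c(O[Si](C(C)C)(C(C)C)C(C)C)c(C(=O)OC(C)(C)C)c1C(OC)OC)OC2=O | intermediate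
28 | tert-butyl 6-(dimethoxymethyl)-4,8-dihydroxy-3-methoxy-1,9-dimethyl-11-oxo-11H-dibenzo[b,e][1,4]dioxepine-7-carboxylate | COc1cc(C)c2c(c1O)Oc1c(c(C)c(O)c(C(=O)OC(C)(C)C)c1C(OC)OC)OC2=O | intermediate
29 | racemic lactol (depsidone with ring D closed as the hydroxy lactone; racemate of 31) | COc1cc(C)c2c(c1O)Oc1c(c(C)c(O)c3c1C(O)OC3=O)OC2=O | intermediate
30 | (R)-lactol propanoate of 31 with both phenols as propanoates (tripropanoate; R at the acylal carbon) | CCC(=O)Oc1c(OC)cc(C)c2c1Oc1c(c(C)c(OC(=O)CC)c3c1[C@H](OC(=O)CC)OC3=O)OC2=O | intermediate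
31 | CNP0211607.1, (R)-lactol | COc1cc(C)c2c(c1O)Oc1c(c(C)c(O)c3c1[C@H](O)OC3=O)OC2=O | target

**Count**

Total: 19 steps. Longest linear sequence: 17 steps (1–6, 8–11, 13–19); steps 7 and 12 are side branches.

**Steps most likely to fail**

1. Step 13 (carries the new-method label). The ester-substituted ketene may be diverted before ring B closes: by cycloaddition through its ester carbonyl, by capture by the acetal oxygen, or by carbene side reactions. The fallback uses known chemistry: the ester is left out of the annulation and the ring D carbonyl is installed afterwards. It sets out from acid 13, which is activated with isobutyl chloroformate and N-methylmorpholine to the mixed anhydride F1 and treated with diazomethane to give the diazomethyl ketone F2, a substrate of the established class. Irradiation of F2 with 20 and warming, as in step 13, should give the pentasubstituted diaryl ether F3, with hydrogen where the ester stood. Hydrogenolysis gives the hydroxy acid F4, carbodiimide lactonisation gives the silyl-protected depsidone F5, and buffered fluoride gives the phenol F6, under the conditions of steps 14–16. Magnesium-mediated ortho-formylation (MgCl2, Et3N, paraformaldehyde) can reach only the one free carbon next to the new phenol and gives the aldehyde F7. Buffered chlorite oxidation gives the acid F8, and aqueous trifluoroacetic acid closes acid and acetal to lactol 29, where the route is rejoined.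

2. Step 10. The malonate or imidazole may displace the aryloxy group at the vinyl carbon, or the enolisable ketoester may cyclise with loss of phenol 8. The fallback bypasses the ketoester stage. It sets out from acid 13, which is converted with 1-chloro-N,N,2-trimethylprop-1-en-1-amine into the acid chloride F9. F9 acylates tert-butyl diazoacetate (2,6-lutidine as acid acceptor, CH2Cl2, 0 °C → rt) to give the diazo ketoester 16 directly, where the route is rejoined.

3. Step 19. The lipase may cleave the hindered esters slowly or incompletely, and the freed lactol may lose configurational purity by ring opening during the release. The fallback gives up the acylation/deacylation pair. It sets out from racemic lactol 29, which is resolved by preparative chromatography on a chiral stationary phase at low temperature with a neutral aprotic eluent. The R enantiomer is collected as 31, and the other enantiomer is re-equilibrated with a trace of base and recycled; no new compound is made (F0).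

**Further compounds**

F1 | step 13 | mixed anhydride of 13 with isobutyl hydrogen carbonate | COc1cc(C)c(C(=O)OCc2ccccc2)c(O/C=C(/C(=O)OC(=O)OCC(C)C)C(OC)OC)c1OCc1ccccc1
F2 | step 13 | benzyl 3-(benzyloxy)-2-{[(1E)-4-diazo-2-(dimethoxymethyl)-3-oxobut-1-en-1-yl]oxy}-4-methoxy-6-methylbenzoate | COc1cc(C)c(C(=O)OCc2ccccc2)c(O/C=C(/C(=O)C=[N+]=[N-])C(OC)OC)c1OCc1ccccc1
F3 | step 13 | benzyl 3-(benzyloxy)-2-[2-(dimethoxymethyl)-6-hydroxy-5-methyl-4-(triisopropylsilyloxy)phenoxy]-4-methoxy-6-methylbenzoate | COc1cc(C)c(C(=O)OCc2ccccc2)c(Oc2c(O)c(C)c(O[Si](C(C)C)(C(C)C)C(C)C)cc2C(OC)OC)c1OCc1ccccc1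
F4 | step 13 | 2-[2-(dimethoxymethyl)-6-hydroxy-5-methyl-4-(triisopropylsilyloxy)phenoxy]-3-hydroxy-4-methoxy-6-methylbenzoic acid | COc1cc(C)c(C(=O)O)c(Oc2c(O)c(C)c(O[Si](C(C)C)(C(C)C)C(C)C)cc2C(OC)OC)c1O
F5 | step 13 | 6-(dimethoxymethyl)-4-hydroxy-3-methoxy-1,9-dimethyl-8-(triisopropylsilyloxy)-11H-dibenzo[b,e][1,4]dioxepin-11-one | COc1cc(C)c2c(c1O)Oc1c(c(C)c(O[Si](C(C)C)(C(C)C)C(C)C)cc1C(OC)OC)OC2=O
F6 | step 13 | 6-(dimethoxymethyl)-4,8-dihydroxy-3-methoxy-1,9-dimethyl-11H-dibenzo[b,e][1,4]dioxepin-11-one | COc1cc(C)c2c(c1O)Oc1c(c(C)c(O)cc1C(OC)OC)OC2=O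
F7 | step 13 | 6-(dimethoxymethyl)-4,8-dihydroxy-3-methoxy-1,9-dimethyl-11-oxo-11H-dibenzo[b,e][1,4]dioxepine-7-carbaldehyde | COc1cc(C)c2c(c1O)Oc1c(c(C)c(O)c(C=O)c1C(OC)OC)OC2=O
F8 | step 13 | 6-(dimethoxymethyl)-4,8-dihydroxy-3-methoxy-1,9-dimethyl-11-oxo-11H-dibenzo[b,e][1,4]dioxepine-7-carboxylic acid | COc1cc(C)c2c(c1O)Oc1c(c(C)c(O)c(C(=O)O)c1C(OC)OC)OC2=O
F9 | step 10 | acid chloride of 13 (E) | COc1cc(C)c(C(=O)OCc2ccccc2)c(O/C=C(/C(Cl)=O)C(OC)OC)c1OCc1ccccc1
F0 | step 19 | none | none
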